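Assumption: the SMILES is taken as drawn, that is (7S,8R) trans-diol, (9S) carbinol, (10E) olefin and (12S,13S) trans-oxolane. Azaphilone numbering is used throughout (O2, C1–C8a, side chain C9–C15).

## Retrosynthetic overview
1. The pyran closes last on an enynone, by C8a–C1 (vinylogous Vilsmeier carbon) and O2–C3 (6-endo oxa-Michael). The same acid stage frees the triol.
2. The key union is C4a–C4. Under blue light and copper, the isopropenyl group of a carvone-derived ketone is exchanged for the terminal alkyne of the side chain.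
3. The carbocycle is bought as (S)-carvone. Its stereocentre sets C7 (epoxidation) and C8 (anti opening) and is then erased.
4. C9–C10 comes from stereospecific lithiation–borylation of (R)-4-TMS-but-3-yn-2-yl carbamate with an E-alkenyl boronate. The C10=C11 geometry comes from carboalumination.
5. The oxolane is made by photochemical 1,5-HAT etherification (C15–O) of the hydroxy ester from L-isoleucine, which supplies C12 and C13. Ring order: carbocycle (bought), then oxolane, then pyran.

## Route

Step 1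
Reactants: 1 (S)-(+)-carvone
Product: 2 (1S,4S,6S)-1-methyl-4-(prop-1-en-2-yl)-7-oxabicyclo[4.1.0]heptan-2-one
Conditions: 35% H2O2, NaOH (0.3 equiv), MeOH, 0 °C
Reagents that add atoms: hydrogen peroxide OO
Why: Weitz–Scheffer nucleophilic epoxidation, in which hydroperoxide adds to the enone face anti to the isopropenyl group, so the bought stereocentre fixes the C7–O bond (7S) while the isolated alkene is inert.

Step 2
Reactants: 2 carvone epoxide
Product: 4 (3aS,6S,7aR)-2,2,3a-trimethyl-6-(prop-1-en-2-yl)hexahydro-1,3-benzodioxol-4-one, via trans-diol 3 (not isolated)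
Conditions: HClO4 (cat.), acetone–H2O 20:1, 23 °C; then 2,2-dimethoxypropane (excess), 23 °C
Reagents that add atoms: water O; 2,2-dimethoxypropane COC(C)(C)OC
Why: acid-catalysed SN2-type epoxide opening followed by transketalisation, in which water attacks the secondary carbon β to C=O with inversion (the quaternary α-carbon is deactivated) to give the trans-diequatorial (7S,8R) diol, which is locked as the trans-fused acetonide.

Step 3
Reactants: 5 L-isoleucine
Product: 6 (2S,3S)-2-hydroxy-3-methylpentanoic acid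
Conditions: NaNO2, 1 M H2SO4, 0→23 °C
Reagents that add atoms: water O
Why: diazotisation with net retention (double inversion through the α-lactone formed by carboxylate participation), leaving C3 untouched.

Step 4
Reactants: 6 hydroxy acid
Product: 7 methyl (2S,3S)-2-hydroxy-3-methylpentanoate
Conditions: MeOH, H2SO4 (cat.), reflux
Reagents that add atoms: methanol CO
Why: Fischer esterification, which masks the acid (it would decarboxylate under hypoiodite conditions) and involves no stereocentre.

Step 5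
Reactants: 7 hydroxy ester
Product: 10 methyl (2S,3S)-3-methyloxolane-2-carboxylate, via alkyl hypoiodite 8 (not isolated), via delta-iodo alcohol 9 (not isolated)
Conditions: PhI(OAc)2 (1.5 equiv), I2 (0.5 equiv), PhCF3, white LED, 25 °C
Reagents that add atoms: none
Why: Suárez hypoiodite reaction (photochemical remote C–H etherification), in which light cleaves the O–I bond of 8, the alkoxyl radical takes a δ-methyl hydrogen by 1,5-HAT, iodine transfer gives 9, and 5-exo-tet displacement closes C15–O without touching the two bought stereocentres.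

Step 6
Reactants: 10 oxolane ester
Product: 12 (2S,3S)-2-ethynyl-3-methyloxolane, via oxolane carbaldehyde 11 (not isolated)
Conditions: DIBAL-H (1.05 equiv), CH2Cl2, −78 °C; then MeOH, K2CO3, MeC(O)C(N2)P(O)(OMe)2, −78→23 °C
Reagents that add atoms: dimethyl (1-diazo-2-oxopropyl)phosphonate CC(=O)C(=[N+]=[N-])P(=O)(OC)OC
Why: DIBAL-H half-reduction and Ohira–Bestmann (Seyferth–Gilbert) homologation in one pot, where the trans aldehyde 11 is also the thermodynamic epimer, so C12 is kept.

Step 7
Reactants: 12 ethynyl oxolane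
Product: 14 2-{(E)-2-[(2S,3S)-3-methyloxolan-2-yl]prop-1-en-1-yl}-4,4,5,5-tetramethyl-1,3,2-dioxaborolane, via alkenylalane 13 (not isolated)
Conditions: Me3Al, Cp2ZrCl2 (20 mol %), CH2Cl2, 0→23 °C; then iPrOBpin, −78→23 °C
Reagents that add atoms: trimethylaluminium C[Al](C)C; 2-isopropoxy-4,4,5,5-tetramethyl-1,3,2-dioxaborolane CC(C)OB1OC(C)(C)C(C)(C)O1
Why: Negishi zirconium-catalysed syn-carboalumination (methyl to the internal carbon, Al to the terminal one) fixes the E trisubstituted olefin, and the Al-to-B exchange goes with retention.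

Step 8
Reactants: 15 (R)-4-(trimethylsilyl)but-3-yn-2-ol
Product: 16 (R)-4-(trimethylsilyl)but-3-yn-2-yl N,N-diisopropylcarbamate
Conditions: iPr2NC(O)Cl, Et3N, DMAP (cat.), CH2Cl2, reflux
Reagents that add atoms: N,N-diisopropylcarbamoyl chloride CC(C)N(C(C)C)C(=O)Cl
Why: O-carbamoylation, which installs the directing and leaving group and leaves the stereocentre untouched.

Step 9
Reactants: 16 propargylic carbamate; 14 alkenyl boronate
Product: 21 (3S,4E)-3-methyl-5-[(2S,3S)-3-methyloxolan-2-yl]hex-4-en-1-yn-3-ol, via lithiated carbamate 17 (not isolated), via lithium boronate complex 18 (not isolated), via tertiary boronic ester 19 (not isolated), via TMS-alkynol 20 (not isolated)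
Conditions: sBuLi, TMEDA, Et2O, −78 °C; 14, −78→23 °C; then NaOH, H2O2, THF, 0 °C; then K2CO3, MeOH, 23 °C
Reagents that add atoms: hydrogen peroxide OO
Why: Hoppe-type lithiation followed by lithiation–borylation, in which deprotonation and borylation go with retention, the alkenyl group migrates anti to the leaving carbamate (Matteson-type 1,2-metallate shift, inversion), and C–B oxidation goes with retention, so the bought (R) centre becomes (9S) with only achiral reagents; methanolysis then removes the alkyne TMS group.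

Step 10
Reactants: 4 acetonide ketone (1.5 equiv); 21 side-chain alkyne
Product: 23 (3aS,7aR)-6-{(3S,4E)-3-hydroxy-3-methyl-5-[(2S,3S)-3-methyloxolan-2-yl]hex-4-en-1-yn-1-yl}-2,2,3a-trimethylhexahydro-1,3-benzodioxol-4-one, via alpha-methoxy hydroperoxide 22 (not isolated)
Conditions: 4, O3, MeOH–CH2Cl2, −78 °C, Ar purge; then 21, Cu(MeCN)4PF6 (10 mol %), tBu3-terpyridine (12 mol %), Cs2CO3 (20 mol %), MeCN, 450 nm LED, 0 °C
Reagents that add atoms: none
Why: Proposed new method: Criegee ozonolysis in MeOH converts the isopropenyl group into hydroperoxide 22, the blue-light-excited terpyridine–Cu(I) acetylide of 21 cleaves its O–O bond by SET, the alkoxyl radical loses methyl acetate by β-scission, and the secondary C4a radical is captured by the Cu(II) acetylide and reductively eliminated to form the C4a–C4 bond in a redox-neutral cycle; the closest known reaction types are iron- or copper-mediated dealkenylative radical functionalisation of such hydroperoxides (alkynyl sulfones, N-nucleophiles) and photoinduced copper-catalysed coupling of alkyl halide-derived radicals with terminal alkynes; the new C4a centre forms as an epimer mixture that step 11 erases, and ozone never meets the olefin of 21.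

Step 11
Reactants: 23 coupled ketone
Product: 24 (3aS,7aR)-6-{(3S,4E)-3-hydroxy-3-methyl-5-[(2S,3S)-3-methyloxolan-2-yl]hex-4-en-1-yn-1-yl}-2,2,3a-trimethyl-7,7a-dihydro-1,3-benzodioxol-4(3aH)-one
Conditions: IBX, 4-methoxypyridine N-oxide, DMSO, 23 °C
Reagents that add atoms: none
Why: IBX α,β-dehydrogenation, in which the ketone can enolise only toward C5 because C7 is quaternary, so only the C4a=C5 enynone can form, and the tertiary alcohol, acetonide, alkyne and olefin are inert.

Step 12
Reactants: 24 enynone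
Product: 29 CNP0502247.2 target compound, via bis-TES silyl dienol ether 25 (not isolated), via dienaminone 26 (not isolated), via hydroxymethylene enynone 27 (not isolated), via target acetonide 28 (not isolated)
Conditions: TESOTf (2.5 equiv), Et3N, CH2Cl2, −78→0 °C; [Me2N=CHCl]Cl, 0 °C; evaporate; AcOH–THF–H2O 3:1:1, 23→40 °C
Reagents that add atoms: (chloromethylene)dimethyliminium chloride C[N+](C)=CCl.[Cl-]; water O
Why: vinylogous Vilsmeier–Haack formylation of a neutral dienol ether at its γ-terminus C8a (as in 6-formylation of steroid 3,5-dienol ethers, with soft enolisation possible only at C8a and the diequatorial acetonide blocking β-elimination), followed by hydrolytic work-up to 27, 6-endo-dig oxa-Michael closure of O2–C3, and mild acid removal of TES and the strained acetonide, with no stereocentre formed or broken.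

## Compound list
1 | (S)-(+)-carvone, (5S)-2-methyl-5-(prop-1-en-2-yl)cyclohex-2-en-1-one | CC1=CC[C@@H](CC1=O)C(C)=C | starting material
2 | (1S,4S,6S)-1-methyl-4-(prop-1-en-2-yl)-7-oxabicyclo[4.1.0]heptan-2-one (oxirane trans to isopropenyl) | C1C(=O)[C@@]2(C)O[C@H]2C[C@@H]1C(C)=C | intermediate
3 | (2S,3R,5S)-2,3-dihydroxy-2-methyl-5-(prop-1-en-2-yl)cyclohexan-1-one (trans-diol) | C1C(=O)[C@@](C)(O)[C@H](O)C[C@@H]1C(C)=C | intermediate
4 | (3aS,6S,7aR)-2,2,3a-trimethyl-6-(prop-1-en-2-yl)hexahydro-1,3-benzodioxol-4-one (trans-fused acetonide of 3) | C1C(=O)[C@@]2(C)OC(C)(C)O[C@@H]2C[C@@H]1C(C)=C | intermediate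
5 | L-isoleucine, (2S,3S)-2-amino-3-methylpentanoic acid | CC[C@H](C)[C@H](N)C(=O)O | starting material
6 | (2S,3S)-2-hydroxy-3-methylpentanoic acid | CC[C@H](C)[C@H](O)C(=O)O | intermediate
7 | methyl (2S,3S)-2-hydroxy-3-methylpentanoate | CC[C@H](C)[C@H](O)C(=O)OC | intermediate
8 | methyl (2S,3S)-2-(iodooxy)-3-methylpentanoate (hypoiodite) | CC[C@H](C)[C@H](OI)C(=O)OC | intermediate
9 | methyl (2S,3S)-2-hydroxy-5-iodo-3-methylpentanoate | ICC[C@H](C)[C@H](O)C(=O)OC | intermediate
10 | methyl (2S,3S)-3-methyloxolane-2-carboxylate (trans) | COC(=O)[C@H]1OCC[C@@H]1C | intermediate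
11 | (2S,3S)-3-methyloxolane-2-carbaldehyde | O=C[C@H]1OCC[C@@H]1C | intermediate
12 | (2S,3S)-2-ethynyl-3-methyloxolane | C#C[C@H]1OCC[C@@H]1C | intermediate
13 | dimethyl{(E)-2-[(2S,3S)-3-methyloxolan-2-yl]prop-1-en-1-yl}alane | C[Al](C)/C=C(\C)[C@H]1OCC[C@@H]1C | intermediate
14 | 2-{(E)-2-[(2S,3S)-3-methyloxolan-2-yl]prop-1-en-1-yl}-4,4,5,5-tetramethyl-1,3,2-dioxaborolane | CC1(C)OB(/C=C(\C)[C@H]2OCC[C@@H]2C)OC1(C)C | intermediate
15 | (R)-4-(trimethylsilyl)but-3-yn-2-ol | C[C@@H](O)C#C[Si](C)(C)C | starting material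
16 | (R)-4-(trimethylsilyl)but-3-yn-2-yl N,N-diisopropylcarbamate | C[C@@H](OC(=O)N(C(C)C)C(C)C)C#C[Si](C)(C)C | intermediate
17 | α-lithiated carbamate (Li in place of the carbinol H, retention) | C[C@@]([Li])(OC(=O)N(C(C)C)C(C)C)C#C[Si](C)(C)C | intermediate
18 | lithium boronate complex of 17 and 14 (B in place of Li, retention) | C[C@@]([B-]1(/C=C(\C)[C@H]2OCC[C@@H]2C)OC(C)(C)C(C)(C)O1)(OC(=O)N(C(C)C)C(C)C)C#C[Si](C)(C)C.[Li+] | intermediate
19 | tertiary propargylic/allylic pinacol boronic ester (alkenyl has displaced OCb with inversion) | C[C@](B1OC(C)(C)C(C)(C)O1)(/C=C(\C)[C@H]2OCC[C@@H]2C)C#C[Si](C)(C)C | intermediate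
20 | (3S,4E)-3-methyl-5-[(2S,3S)-3-methyloxolan-2-yl]-1-(trimethylsilyl)hex-4-en-1-yn-3-ol | C[C@](O)(/C=C(\C)[C@H]1OCC[C@@H]1C)C#C[Si](C)(C)C | intermediate
21 | (3S,4E)-3-methyl-5-[(2S,3S)-3-methyloxolan-2-yl]hex-4-en-1-yn-3-ol | C#C[C@@](C)(O)/C=C(\C)[C@H]1OCC[C@@H]1C | intermediate
22 | (3aS,6S,7aR)-6-(2-hydroperoxy-2-methoxypropan-2-yl... i.e. 1-hydroperoxy-1-methoxyethyl)-2,2,3a-trimethylhexahydro-1,3-benzodioxol-4-one (peroxyketal carbon unselective) | C1C(=O)[C@@]2(C)OC(C)(C)O[C@@H]2C[C@@H]1C(C)(OC)OO | intermediate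
23 | (3aS,7aR)-6-{(3S,4E)-3-hydroxy-3-methyl-5-[(2S,3S)-3-methyloxolan-2-yl]hex-4-en-1-yn-1-yl}-2,2,3a-trimethylhexahydro-1,3-benzodioxol-4-one (C6 epimer mixture) | C1C(=O)[C@@]2(C)OC(C)(C)O[C@@H]2CC1C#C[C@@](C)(O)/C=C(\C)[C@H]3OCC[C@@H]3C | intermediate
24 | enynone: 5,6-dehydro derivative of 23 (C4a=C5 conjugated with C6=O and the alkyne) | O=C1C=C(C#C[C@@](C)(O)/C=C(\C)[C@H]3OCC[C@@H]3C)C[C@H]2OC(C)(C)O[C@]12C | intermediate
25 | bis-TES compound: C6-O-TES 1,3-dienol ether (C6=C5, C4a=C8a) with C9-O-TES | CC[Si](CC)(CC)OC1=CC(C#C[C@@](C)(O[Si](CC)(CC)CC)/C=C(\C)[C@H]3OCC[C@@H]3C)=C[C@H]2OC(C)(C)O[C@]12C | intermediate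
26 | (E)-C8a-(dimethylaminomethylene) enynone, C9-O-TES (dienaminone) | CN(C)/C=C1\C(C#C[C@@](C)(O[Si](CC)(CC)CC)/C=C(\C)[C@H]3OCC[C@@H]3C)=CC(=O)[C@@]2(C)OC(C)(C)O[C@H]12 | intermediate
27 | C8a-(hydroxymethylene) enynone, C9-OH free, acetonide on | O/C=C1\C(C#C[C@@](C)(O)/C=C(\C)[C@H]3OCC[C@@H]3C)=CC(=O)[C@@]2(C)OC(C)(C)O[C@H]12 | intermediate
28 | 7,8-O-isopropylidene derivative of the target | C/C(=C\[C@](C)(O)C1=CC2=CC(=O)[C@@]3(C)OC(C)(C)O[C@@H]3C2=CO1)[C@H]4OCC[C@@H]4C | intermediate
29 | CNP0502247.2, (7S,8R)-7,8-dihydroxy-3-{(2S,3E)-2-hydroxy-4-[(2S,3S)-3-methyloxolan-2-yl]pent-3-en-2-yl}-7-methyl-7,8-dihydro-6H-isochromen-6-one | C/C(=C\[C@](C)(O)C1=CC2=CC(=O)[C@@](C)(O)[C@H](O)C2=CO1)[C@H]1OCC[C@@H]1C | target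

Total step count: 12.
Longest linear sequence: 9 steps (5 → 6 → 7 → 10 → 12 → 14 → 21 → 23 → 24 → 29).

## Steps most likely to fail

**Step 10 (the new coupling).** The risks are Glaser dimerisation of 21, Cu(II)-induced elimination of the C4a radical, and thermal peroxide side reactions.
- The fallback uses known chemistry, sets out from 4 (with 21) and returns at 24, so step 11 is no longer needed.
- 4 is ozonised in MeOH as before to 22, and FeSO4/TEMPO traps the radical as the C4a TEMPO ether F1.
- mCPBA oxidises F1 to the acetonide 1,3-dione F2.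
- Tf2O/2,6-lutidine sulfonylates the less hindered enol oxygen to give the vinylogous triflate F3.
- A Pd(PPh3)2Cl2/CuI/Et3N Sonogashira coupling of F3 with 21 gives 24.

**Step 5.** The 1,5-HAT is from a primary C–H and competes with β-scission to a sec-butyl radical.
- The fallback sets out from 5 and returns at 10, and uses a nitrogen radical, which cannot fragment in this way.
- tBuOCl gives N-chloro-L-isoleucine F4.
- Hofmann–Löffler–Freytag photolysis in 85% H2SO4 gives 5-chloro-L-isoleucine F5.
- NaNO2 added to the diluted acid gives, with retention, the 5-chloro hydroxy acid F6.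
- MeOH/H+ gives the 5-chloro hydroxy ester F7, and NaH in THF closes the ring to 10.

**Step 12.** The iminium ion could attack C5 instead of C8a, or damage the tertiary allylic silyl ether. C8 could also epimerise in acid.
- The fallback puts C1 on the ring before the side chain arrives. It sets out from 4 (taken to F3 as described above) and returns at 27.
- TESOTf/Et3N converts F3 into the silyl dienol ether triflate F8.
- The Vilsmeier salt followed by Et3N gives the aminomethylene triflate F9. Regioisomers can be separated here on cheap material.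
- Sonogashira coupling of F9 with 21 gives the free-hydroxy dienaminone F10.
- Aqueous AcOH hydrolyses F10 to 27, which goes on to 28 and 29 in the same flask.

## Further compounds
F1 | step 10 | C4a TEMPO ether, (3aS,7aR)-2,2,3a-trimethyl-6-[(2,2,6,6-tetramethylpiperidin-1-yl)oxy]hexahydro-1,3-benzodioxol-4-one | CC1(C)CCCC(C)(C)N1OC2CC(=O)[C@@]3(C)OC(C)(C)O[C@@H]3C2
F2 | step 10 | acetonide 1,3-dione, (3aS,7aR)-2,2,3a-trimethyltetrahydro-1,3-benzodioxole-4,6-dione | O=C1CC(=O)[C@@]2(C)OC(C)(C)O[C@@H]2C1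
F3 | step 10 | vinylogous triflate, (3aS,7aR)-2,2,3a-trimethyl-4-oxo-3a,4,7,7a-tetrahydro-1,3-benzodioxol-6-yl trifluoromethanesulfonate | O=C1C=C(OS(=O)(=O)C(F)(F)F)C[C@H]2OC(C)(C)O[C@]12C
F4 | step 5 | N-chloro-L-isoleucine | CC[C@H](C)[C@H](NCl)C(=O)O
F5 | step 5 | 5-chloro-L-isoleucine, (2S,3S)-2-amino-5-chloro-3-methylpentanoic acid | ClCC[C@H](C)[C@H](N)C(=O)O
F6 | step 5 | 5-chloro hydroxy acid, (2S,3S)-5-chloro-2-hydroxy-3-methylpentanoic acid | ClCC[C@H](C)[C@H](O)C(=O)O
F7 | step 5 | 5-chloro hydroxy ester, methyl (2S,3S)-5-chloro-2-hydroxy-3-methylpentanoate | ClCC[C@H](C)[C@H](O)C(=O)OC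
F8 | step 12 | silyl dienol ether triflate, C6-O-TES 1,3-diene carrying C4a-OTf | CC[Si](CC)(CC)OC1=CC(OS(=O)(=O)C(F)(F)F)=C[C@H]2OC(C)(C)O[C@]12C
F9 | step 12 | aminomethylene triflate, (Z)-C8a-(dimethylaminomethylene) derivative of F3 | CN(C)/C=C1\C(OS(=O)(=O)C(F)(F)F)=CC(=O)[C@@]2(C)OC(C)(C)O[C@H]12
F10 | step 12 | free-hydroxy dienaminone, C9-OH analogue of 26 | CN(C)/C=C1\C(C#C[C@@](C)(O)/C=C(\C)[C@H]3OCC[C@@H]3C)=CC(=O)[C@@]2(C)OC(C)(C)O[C@H]12
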